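**Strategy.** Everything rests on disconnecting the O4–C3 bond of the dioxane ring (O1, C2 carrying syringyl ring B, C3 carrying CH2OH, O4 on C4a of ring A). A single intramolecular Mitsunobu etherification closes this ring and inverts C3. It exploits the pairing of the secondary C3 carbinol with the O4 phenol, the most acidic O–H of ring A because it sits para to the C7 formyl group. The precursor is an erythro 3-aryl-3-aryloxypropane-1,2-diol with the primary hydroxyl silylated and the ring B phenol pivaloylated, obtained from a Sharpless epoxide by benzylic opening with inversion. Two inversions turn the trans epoxide into the trans-(2S,3S) benzodioxane.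

Key step: step 9

Remark on the chemistry: locants are O1, C2 (carries ring B), C3 (carries CH2OH), O4, C4a–C8a (ring A). The target is the trans-(2S,3S) isomer, which requires the (2R,3R)-epoxide and therefore the D-(−)-tartrate ligand.

**Step 1**
Reactants: 1 syringaldehyde; 2 triethyl phosphonoacetate
Product: 3 ethyl (E)-sinapate, i.e. ethyl (2E)-3-(4-hydroxy-3,5-dimethoxyphenyl)prop-2-enoate
Conditions: NaH (2.3 equiv), THF, 0 °C → 60 °C; then 1 M HCl
Reagents that add atoms: none
Why: Horner–Wadsworth–Emmons olefination: the extra equivalent of NaH covers the phenol, the stabilised phosphonate anion still adds to the aldehyde on warming, and reversible addition before elimination should give the (E)-cinnamate.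

**Step 2**
Reactants: 3 ethyl (E)-sinapate
Product: 4 (E)-sinapyl alcohol, i.e. 4-[(1E)-3-hydroxyprop-1-en-1-yl]-2,6-dimethoxyphenol
Conditions: iBu2AlH (4 equiv), toluene, −78 → 0 °C; aq. KNaC4H4O6 work-up
Reagents that add atoms: none
Why: 1,2-reduction of the conjugated ester by iBu2AlH (ester to allylic alcohol), with one equivalent of hydride spent on the phenol and the alkene geometry untouched.

**Step 3**
Reactants: 4 (E)-sinapyl alcohol
Product: 5 4-[(1E)-3-hydroxyprop-1-en-1-yl]-2,6-dimethoxyphenyl pivalate
Conditions: PivCl (1.2 equiv), 1 M aq. NaOH (1.1 equiv), Bu4NHSO4 (5 mol%), CH2Cl2, 0 °C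
Reagents that add atoms: pivaloyl chloride, CC(C)(C)C(=O)Cl
Why: Schotten–Baumann acylation under phase transfer: dilute hydroxide ionises only the phenol, and the phenoxide ion pair is acylated far faster than the neutral primary alcohol.

**Step 4**
Reactants: 5 4-[(1E)-3-hydroxyprop-1-en-1-yl]-2,6-dimethoxyphenyl pivalate
Product: 6 4-[(2R,3R)-3-(hydroxymethyl)oxiran-2-yl]-2,6-dimethoxyphenyl pivalate (trans epoxy alcohol)
Conditions: Ti(OiPr)4 (10 mol%), D-(−)-diisopropyl tartrate (12 mol%), tBuOOH (2 equiv, decane), 4 Å MS, CH2Cl2, −20 °C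
Reagents that add atoms: tert-butyl hydroperoxide, CC(C)(C)OO
Why: Sharpless asymmetric epoxidation: the Ti(OiPr)4–D-(−)-tartrate catalyst binds the allylic alkoxide and the peroxide and delivers oxygen to one enantioface of the (E)-alkene (reagent control), which should set both epoxide carbons as 2R,3R as it does for (E)-cinnamyl alcohol, while the pivalate keeps the aryl group from ionising the product.

**Step 5**
Reactants: 7 3,4-dihydroxy-5-methoxybenzaldehyde
Product: 8 3-hydroxy-5-methoxy-4-(prop-2-en-1-yloxy)benzaldehyde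
Conditions: allyl bromide (1.05 equiv), NaHCO3 (1.5 equiv), DMF, 40 °C
Reagents that add atoms: allyl bromide, C=CCBr
Why: Williamson etherification under weak-base control: hydrogencarbonate ionises only the 4-OH, which is para to the formyl group and so the more acidic one, and the mono-phenoxide is allylated there.

**Step 6**
Reactants: 6 4-[(2R,3R)-3-(hydroxymethyl)oxiran-2-yl]-2,6-dimethoxyphenyl pivalate; 8 3-hydroxy-5-methoxy-4-(prop-2-en-1-yloxy)benzaldehyde
Product: 9 4-[(1S,2R)-1-[5-formyl-3-methoxy-2-(prop-2-en-1-yloxy)phenoxy]-2,3-dihydroxypropyl]-2,6-dimethoxyphenyl pivalate (erythro diol)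
Conditions: 8 (1.5 equiv), Ti(OiPr)4 (1.5 equiv), toluene, rt, iPrOH stripped; then 6, toluene, rt → 45 °C; 10% aq. tartaric acid
Reagents that add atoms: none
Why: Ti(OiPr)4-mediated nucleophilic opening of a 2,3-epoxy alcohol: the substrate alkoxide binds titanium, the epoxide oxygen is activated in the chelate and the aryloxide attacks the benzylic carbon from the rear (SN2), so that carbon is inverted to S, the carbinol carbon stays R and the erythro diol should result.

**Step 7**
Reactants: 9 erythro diol
Product: 10 4-[(1S,2R)-3-(tert-butyldimethylsilyloxy)-1-[5-formyl-3-methoxy-2-(prop-2-en-1-yloxy)phenoxy]-2-hydroxypropyl]-2,6-dimethoxyphenyl pivalate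
Conditions: TBSCl (1.1 equiv), imidazole (2 equiv), CH2Cl2, 0 °C
Reagents that add atoms: tert-butyldimethylsilyl chloride, CC(C)(C)[Si](C)(C)Cl
Why: Silyl ether formation with a bulky chlorosilane, which discriminates the primary from the hindered secondary hydroxyl; the only phenol is still masked as its allyl ether.

**Step 8**
Reactants: 10 primary silyl ether with allyl-protected phenol
Product: 11 4-[(1S,2R)-3-(tert-butyldimethylsilyloxy)-1-(5-formyl-2-hydroxy-3-methoxyphenoxy)-2-hydroxypropyl]-2,6-dimethoxyphenyl pivalate (erythro; O4 phenol free)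
Conditions: Pd(PPh3)4 (5 mol%), N-methylaniline (3 equiv), THF, rt
Reagents that add atoms: none
Why: Tsuji–Trost deallylation: zerovalent palladium ionises the aryl allyl ether, whose phenoxide (para to the formyl group) is a good leaving group, and N-methylaniline traps the π-allyl complex without touching aldehyde, pivalate or silyl ether.

**Step 9**
Reactants: 11 erythro hydroxy phenol
Product: 12 4-[(2S,3S)-3-[(tert-butyldimethylsilyloxy)methyl]-7-formyl-5-methoxy-2,3-dihydro-1,4-benzodioxin-2-yl]-2,6-dimethoxyphenyl pivalate (trans)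
Conditions: PPh3 (1.5 equiv), DIAD (1.5 equiv, slow addition), THF (0.02 M), 0 °C → rt
Reagents that add atoms: none
Why: PPh3 and DIAD give the phosphonium betaine, which is protonated by the O4 phenol (para to the formyl group and the only acidic O–H) and then turns the C3 hydroxyl into an alkoxyphosphonium ion that the phenoxide displaces from the rear with loss of Ph3P=O. The closest known reaction type is the intramolecular Mitsunobu etherification of a phenol with a secondary alcohol, as used to close 2,3-disubstituted 1,4-benzodioxanes. The dioxane ring closes in the 6-exo-tet mode by forming O4–C3. C3 becomes S by stereospecific SN2 inversion of the R carbinol inherited from the epoxide, and C2 (S) is not touched, so the erythro precursor should give the trans ring (substrate-controlled, stereospecific). The step needs substitution to win over aryl migration from C2, elimination towards the enol ether and intermolecular etherification: the pivalate makes ring B a poor neighbouring group, the acidic phenol leaves only a weakly basic phenoxide in solution, the silyl ether removes the one other hydroxyl that could give a seven-membered ring or an epoxide, and dilution suppresses dimers.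

**Step 10**
Reactants: 12 protected trans-benzodioxane aldehyde
Product: 13 (2S,3S)-3-[(tert-butyldimethylsilyloxy)methyl]-2-(4-hydroxy-3,5-dimethoxyphenyl)-5-methoxy-2,3-dihydro-1,4-benzodioxine-7-carbaldehyde
Conditions: K2CO3 (0.2 equiv), MeOH–THF (3:1), rt
Reagents that add atoms: none
Why: Base-catalysed transesterification (methanolysis) of an aryl ester, whose phenoxide is a good leaving group; the primary silyl ether and the non-enolisable aryl aldehyde are inert to carbonate in methanol, and the step is placed before the enal exists.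

**Step 11**
Reactants: 13 phenolic benzodioxane aldehyde; 14 (triphenylphosphoranylidene)acetaldehyde
Product: 15 (2E)-3-[(2S,3S)-3-[(tert-butyldimethylsilyloxy)methyl]-2-(4-hydroxy-3,5-dimethoxyphenyl)-5-methoxy-2,3-dihydro-1,4-benzodioxin-7-yl]prop-2-enal
Conditions: 14 (1.3 equiv), toluene, 80 °C
Reagents that add atoms: none
Why: Wittig olefination with a stabilised ylide, which should give the (E)-enal through the reversible, trans-selective oxaphosphetane pathway and is too weakly basic to deprotonate the ring B phenol.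

**Step 12**
Reactants: 15 silyl-protected enal
Product: 16 bilagrewin, (2E)-3-[(2S,3S)-3-(hydroxymethyl)-2-(4-hydroxy-3,5-dimethoxyphenyl)-5-methoxy-2,3-dihydro-1,4-benzodioxin-7-yl]prop-2-enal
Conditions: HF·pyridine, pyridine, THF, 0 °C → rt
Reagents that add atoms: none
Why: Fluoride-mediated desilylation driven by Si–F bond formation; pyridine-buffered HF cleaves the primary silyl ether and should leave the enal, the phenol and the benzylic aryl ether untouched.

**Compound list**

1 | syringaldehyde | COc1cc(C=O)cc(OC)c1O | starting material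
2 | triethyl phosphonoacetate | CCOC(=O)CP(=O)(OCC)OCC | starting material
3 | ethyl (E)-sinapate | CCOC(=O)/C=C/c1cc(OC)c(O)c(OC)c1 | intermediate
4 | (E)-sinapyl alcohol | OC/C=C/c1cc(OC)c(O)c(OC)c1 | intermediate
5 | 4-[(1E)-3-hydroxyprop-1-en-1-yl]-2,6-dimethoxyphenyl pivalate | COc1cc(/C=C/CO)cc(OC)c1OC(=O)C(C)(C)C | intermediate
6 | 4-[(2R,3R)-3-(hydroxymethyl)oxiran-2-yl]-2,6-dimethoxyphenyl pivalate | OC[C@H]1O[C@@H]1c1cc(OC)c(OC(=O)C(C)(C)C)c(OC)c1 | intermediate
7 | 3,4-dihydroxy-5-methoxybenzaldehyde | COc1cc(C=O)cc(O)c1O | starting material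
8 | 3-hydroxy-5-methoxy-4-(prop-2-en-1-yloxy)benzaldehyde | COc1cc(C=O)cc(O)c1OCC=C | intermediate
9 | 4-[(1S,2R)-1-[5-formyl-3-methoxy-2-(prop-2-en-1-yloxy)phenoxy]-2,3-dihydroxypropyl]-2,6-dimethoxyphenyl pivalate | COc1cc([C@H](Oc2cc(C=O)cc(OC)c2OCC=C)[C@H](O)CO)cc(OC)c1OC(=O)C(C)(C)C | intermediate
10 | 4-[(1S,2R)-3-(tert-butyldimethylsilyloxy)-1-[5-formyl-3-methoxy-2-(prop-2-en-1-yloxy)phenoxy]-2-hydroxypropyl]-2,6-dimethoxyphenyl pivalate | COc1cc([C@H](Oc2cc(C=O)cc(OC)c2OCC=C)[C@H](O)CO[Si](C)(C)C(C)(C)C)cc(OC)c1OC(=O)C(C)(C)C | intermediate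
11 | 4-[(1S,2R)-3-(tert-butyldimethylsilyloxy)-1-(5-formyl-2-hydroxy-3-methoxyphenoxy)-2-hydroxypropyl]-2,6-dimethoxyphenyl pivalate | COc1cc([C@H](Oc2cc(C=O)cc(OC)c2O)[C@H](O)CO[Si](C)(C)C(C)(C)C)cc(OC)c1OC(=O)C(C)(C)C | intermediate
12 | 4-[(2S,3S)-3-[(tert-butyldimethylsilyloxy)methyl]-7-formyl-5-methoxy-2,3-dihydro-1,4-benzodioxin-2-yl]-2,6-dimethoxyphenyl pivalate | COc1cc([C@@H]2Oc3cc(C=O)cc(OC)c3O[C@H]2CO[Si](C)(C)C(C)(C)C)cc(OC)c1OC(=O)C(C)(C)C | intermediate
13 | (2S,3S)-3-[(tert-butyldimethylsilyloxy)methyl]-2-(4-hydroxy-3,5-dimethoxyphenyl)-5-methoxy-2,3-dihydro-1,4-benzodioxine-7-carbaldehyde | COc1cc([C@@H]2Oc3cc(C=O)cc(OC)c3O[C@H]2CO[Si](C)(C)C(C)(C)C)cc(OC)c1O | intermediate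
14 | (triphenylphosphoranylidene)acetaldehyde | O=CC=P(c1ccccc1)(c1ccccc1)c1ccccc1 | starting material
15 | (2E)-3-[(2S,3S)-3-[(tert-butyldimethylsilyloxy)methyl]-2-(4-hydroxy-3,5-dimethoxyphenyl)-5-methoxy-2,3-dihydro-1,4-benzodioxin-7-yl]prop-2-enal | COc1cc([C@@H]2Oc3cc(/C=C/C=O)cc(OC)c3O[C@H]2CO[Si](C)(C)C(C)(C)C)cc(OC)c1O | intermediate
16 | bilagrewin | COc1cc([C@@H]2Oc3cc(/C=C/C=O)cc(OC)c3O[C@H]2CO)cc(OC)c1O | target

**Total step count:** 12

**Longest linear sequence:** 11 steps (steps 1–4 and 6–12; step 5 is a one-step side branch)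

**Steps most likely to fail**

Step 6. The opening may lose regio- or stereocontrol: attack at the non-benzylic epoxide carbon, isopropoxide competing with the aryloxide, or partial ionisation of the benzylic C–O bond on the Lewis acid, which would erode the erythro configuration. The fallback sets out from 6 and returns at 10. The primary hydroxyl of 6 is silylated first (TBSCl, imidazole, CH2Cl2, 0 °C) to give the epoxy silyl ether 4-[(2R,3R)-3-[(tert-butyldimethylsilyloxy)methyl]oxiran-2-yl]-2,6-dimethoxyphenyl pivalate F1. F1 is then opened by phenol 8 under base catalysis without any Lewis acid (Cs2CO3, 0.3 equiv, DMF, 60 °C). With the hydroxyl capped no epoxide migration is possible, the carbon next to the CH2O group is deactivated towards SN2, and the caesium phenoxide should attack the benzylic carbon with inversion. This delivers 10 directly and saves the separate silylation.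

Step 9. The alkoxyphosphonium ion may be diverted into elimination or neighbouring-group pathways, or the betaine may add to the aldehyde, instead of clean rearside closure. The fallback sets out from 10 and returns at 12, forming the same O4–C3 bond by a two-stage Williamson closure. The secondary hydroxyl of 10 is mesylated (MsCl, Et3N, CH2Cl2, 0 °C) to give the mesylate 4-[(1S,2R)-3-(tert-butyldimethylsilyloxy)-1-[5-formyl-3-methoxy-2-(prop-2-en-1-yloxy)phenoxy]-2-(methanesulfonyloxy)propyl]-2,6-dimethoxyphenyl pivalate F2. The allyl ether is removed as in step 8 (Pd(PPh3)4, N-methylaniline, THF, rt) to give the phenol mesylate 4-[(1S,2R)-3-(tert-butyldimethylsilyloxy)-1-(5-formyl-2-hydroxy-3-methoxyphenoxy)-2-(methanesulfonyloxy)propyl]-2,6-dimethoxyphenyl pivalate F3. K2CO3 in MeCN at 50 °C then lets the phenoxide displace the mesylate with inversion (6-exo-tet) to give 12.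

Step 11. Olefination of the electron-rich aryl aldehyde may stay incomplete while the product enal is homologated further by the same ylide. The fallback sets out from 13 and returns at 15, building the enal in separate redox stages. Horner–Wadsworth–Emmons reaction of 13 with 2 (NaH, 2.3 equiv, THF, 0 °C → rt) should give ethyl (2E)-3-[(2S,3S)-3-[(tert-butyldimethylsilyloxy)methyl]-2-(4-hydroxy-3,5-dimethoxyphenyl)-5-methoxy-2,3-dihydro-1,4-benzodioxin-7-yl]prop-2-enoate F4. Reduction with iBu2AlH (4 equiv, CH2Cl2, −78 °C) gives the allylic alcohol 4-[(2S,3S)-3-[(tert-butyldimethylsilyloxy)methyl]-7-[(1E)-3-hydroxyprop-1-en-1-yl]-5-methoxy-2,3-dihydro-1,4-benzodioxin-2-yl]-2,6-dimethoxyphenol F5. MnO2 in CH2Cl2 at rt oxidises only the allylic alcohol and gives 15.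

**Further compounds**

F1 | step 6 | 4-[(2R,3R)-3-[(tert-butyldimethylsilyloxy)methyl]oxiran-2-yl]-2,6-dimethoxyphenyl pivalate | CC(C)(C)[Si](C)(C)OC[C@H]1O[C@@H]1c1cc(OC)c(OC(=O)C(C)(C)C)c(OC)c1
F2 | step 9 | 4-[(1S,2R)-3-(tert-butyldimethylsilyloxy)-1-[5-formyl-3-methoxy-2-(prop-2-en-1-yloxy)phenoxy]-2-(methanesulfonyloxy)propyl]-2,6-dimethoxyphenyl pivalate | COc1cc([C@H](Oc2cc(C=O)cc(OC)c2OCC=C)[C@H](OS(C)(=O)=O)CO[Si](C)(C)C(C)(C)C)cc(OC)c1OC(=O)C(C)(C)C
F3 | step 9 | 4-[(1S,2R)-3-(tert-butyldimethylsilyloxy)-1-(5-formyl-2-hydroxy-3-methoxyphenoxy)-2-(methanesulfonyloxy)propyl]-2,6-dimethoxyphenyl pivalate | COc1cc([C@H](Oc2cc(C=O)cc(OC)c2O)[C@H](OS(C)(=O)=O)CO[Si](C)(C)C(C)(C)C)cc(OC)c1OC(=O)C(C)(C)C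
F4 | step 11 | ethyl (2E)-3-[(2S,3S)-3-[(tert-butyldimethylsilyloxy)methyl]-2-(4-hydroxy-3,5-dimethoxyphenyl)-5-methoxy-2,3-dihydro-1,4-benzodioxin-7-yl]prop-2-enoate | COc1cc([C@@H]2Oc3cc(/C=C/C(=O)OCC)cc(OC)c3O[C@H]2CO[Si](C)(C)C(C)(C)C)cc(OC)c1O
F5 | step 11 | 4-[(2S,3S)-3-[(tert-butyldimethylsilyloxy)methyl]-7-[(1E)-3-hydroxyprop-1-en-1-yl]-5-methoxy-2,3-dihydro-1,4-benzodioxin-2-yl]-2,6-dimethoxyphenol | COc1cc([C@@H]2Oc3cc(/C=C/CO)cc(OC)c3O[C@H]2CO[Si](C)(C)C(C)(C)C)cc(OC)c1O
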